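**Strategy.** Both flavan units are the same 2,3-cis (2R,3R) 7,8-dioxygenated flavan, so one monomer serves twice and the interflavan C4–C6 bond is made last through the C4 benzylic cation. Ring C of the monomer is closed by a formal [4+2] annulation that forges O1–C8a and C4a–C4 in one pot: a rhodium carbenoid from an ortho-quinone diazide (future ring A) inserts into the C2 carbinol O–H of an aldol-derived syn acetal, and the unveiled phenol ether cyclises onto the acetal carbon C4. The step exploits the pyrogallol pattern of ring A: the C8 oxygen is the diazide carbonyl next to C8a, and C4a, para to O7, is the nucleophilic carbon.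

Key step: step 9

Remark: the target is read as epioritin-(4β→6)-epioritin-4β-ol, with both units (2R,3R,4S), i.e. 2,3-cis-3,4-trans (epioritin = (2R,3R)-7,8,4′-trihydroxyflavan-3-ol). Flavan numbering (O1, C2, C3, C4, C4a, C5–C8, C8a; rings A, B, C) is used for all chromans and their acyclic precursors. Compound 16 is divided: one part becomes the lower unit (via 17), the other the upper unit.

**Step 1**
Reactants: 1 (4S)-4-benzyl-1,3-oxazolidin-2-one; 2 (benzyloxy)acetyl chloride
Product: 3 (4S)-4-benzyl-3-[(benzyloxy)acetyl]-1,3-oxazolidin-2-one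
Conditions: n-BuLi, THF, −78 °C; then 2, −78 → 0 °C
Reagents that add atoms: none
Why: N-acylation of the lithiated oxazolidinone by the acid chloride should give the glycolate imide cleanly, and the auxiliary stereocenter is not touched.

**Step 2**
Reactants: 3; 4 4-(benzyloxy)benzaldehyde
Product: 5 (4S)-4-benzyl-3-[(2S,3R)-2-(benzyloxy)-3-[4-(benzyloxy)phenyl]-3-hydroxypropanoyl]-1,3-oxazolidin-2-one
Conditions: Bu2BOTf, Et3N, CH2Cl2, −78 → 0 °C; then 4, −78 → 0 °C; pH 7 buffer, MeOH, H2O2
Reagents that add atoms: none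
Why: Evans syn-aldol reaction, in which the Z-boron enolate reacts through a Zimmerman–Traxler chair with the auxiliary benzyl group shielding one enolate face, should set both carbinol centers (future C3 and C2) as the (2S,3R)-syn pair with the C3 oxygen already differentiated as its benzyl ether.

**Step 3**
Reactants: 5
Product: 6 (2S,3R)-2-(benzyloxy)-3-[4-(benzyloxy)phenyl]-3-hydroxy-N-methoxy-N-methylpropanamide
Conditions: MeNH(OMe)·HCl, AlMe3, THF, −20 → 0 °C; aq. potassium sodium tartrate
Reagents that add atoms: N,O-dimethylhydroxylamine hydrochloride, CNOC.Cl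
Why: Aluminium amide transamination to the Weinreb amide, assisted by the free β-hydroxyl, should release the auxiliary without touching the two stereocenters.

**Step 4**
Reactants: 6
Product: 7 (2S,3R)-2-(benzyloxy)-3-[4-(benzyloxy)phenyl]-3-hydroxypropanal
Conditions: i-Bu2AlH (2.5 equiv), THF, −78 °C; aq. potassium sodium tartrate
Reagents that add atoms: none
Why: Reduction of the Weinreb amide should stop at the aldehyde through the chelated tetrahedral intermediate, and the low temperature protects the α-stereocenter from epimerisation.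

**Step 5**
Reactants: 7
Product: 8 (1R,2S)-2-(benzyloxy)-1-[4-(benzyloxy)phenyl]-3,3-dimethoxypropan-1-ol
Conditions: HC(OMe)3, pyridinium p-toluenesulfonate (cat.), MeOH, 0 °C → rt
Reagents that add atoms: trimethyl orthoformate, COC(OC)OC; methanol, CO
Why: Acid-catalysed acetalisation should mask the aldehyde as the latent C4 electrophile and leave the C2 carbinol as the only free O–H, with no stereocenter involved.

**Step 6**
Reactants: 9 3-nitrobenzene-1,2-diol (3-nitrocatechol)
Product: 10 2-(benzyloxy)-6-nitrophenol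
Conditions: NaH (2.2 equiv), DMSO, rt; BnBr (1.0 equiv); aq. HCl
Reagents that add atoms: benzyl bromide, BrCc1ccccc1
Why: Williamson etherification of the dianion, in which the phenoxide meta to the nitro group is the more nucleophilic oxygen, should benzylate the future O7 and leave the hydroxyl next to the nitro group free.

**Step 7**
Reactants: 10
Product: 11 2-amino-6-(benzyloxy)phenol
Conditions: H2 (1 atm), Pt/C (sulfided), EtOAc, rt
Reagents that add atoms: none
Why: Catalytic hydrogenation over sulfided platinum should reduce the nitro group chemoselectively without hydrogenolysis of the aryl benzyl ether.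

**Step 8**
Reactants: 11
Product: 12 2-(benzyloxy)-6-diazocyclohexa-2,4-dien-1-one (ortho-quinone diazide)
Conditions: NaNO2, aq. HCl, THF, 0 °C; then NaHCO3 to pH 8, dark; used at once as a solution
Reagents that add atoms: sodium nitrite, [Na+].[O-]N=O
Why: Diazotisation of the ortho-aminophenol and deprotonation of the 2-hydroxybenzenediazonium salt should give the ortho-quinone diazide, with the diazo carbon at the future C8a and the carbonyl at the future C8.

**Step 9**
Reactants: 8; 12
Product: 15 (2R,3S,4S)-3,7-bis(benzyloxy)-2-[4-(benzyloxy)phenyl]-4-(benzylsulfanyl)-3,4-dihydro-2H-chromen-8-ol, via aryl ether phenol 13 (not isolated), via 4-methoxyflavan 14 (not isolated)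
Conditions: Rh2(OAc)4 (2 mol %), ClCH2CH2Cl, 60 °C, dark, slow addition of 12 (1.5 equiv) until consumed; then −40 °C, Me3SiOTf (0.3 equiv); then BnSH (3 equiv), −40 → 0 °C
Reagents that add atoms: phenylmethanethiol, SCc1ccccc1
Why: Rh2(OAc)4 converts diazide 12 into a carbenoid at the future C8a that inserts into the only free O–H of 8 (oxonium ylide, proton shift, tautomerisation to the phenol), which forms O1–C8a and unveils the C8 hydroxyl of 13; Me3SiOTf then ionises the acetal to an oxocarbenium ion at C4 that is attacked by C4a, forming C4a–C4, and the 4-methoxy group of 14 (either C4 epimer) is exchanged for BnS through the C4 cation. The closest known reaction types are the rhodium-catalysed O–H insertion of ortho-quinone diazides into alcohols, the acetal–arene Friedel–Crafts cyclisation and the thiolysis of 4-oxygenated flavans. Ring C closes in the 6-exo-trig mode, the arene carbon C4a adding to the exocyclic C4=O+ bond. C2 and C3 are carried unchanged from 8 because no bond to them is broken, and C4 is set under substrate control by attack of the thiol on the planar cation anti to the 3-benzyloxy group (3,4-trans, 4β). The step needs chemoselective insertion into O–H (a single free hydroxyl, slow addition of 12) and ring closure at C4a only, which is secured because C4a is the sole free position ortho to O1 and is para to O7; thiol capture keeps the product from self-condensing through its C4 cation.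

**Step 10**
Reactants: 15
Product: 16 (2R,3S,4S)-3,7,8-tris(benzyloxy)-2-[4-(benzyloxy)phenyl]-4-(benzylsulfanyl)-3,4-dihydro-2H-chromene
Conditions: BnBr, K2CO3, DMF, rt
Reagents that add atoms: benzyl bromide, BrCc1ccccc1
Why: Williamson benzylation of the C8 phenol should leave C6, ortho to O7 and para to O1, as the most nucleophilic ring A carbon for the later coupling and make the final deprotection uniform.

**Step 11**
Reactants: 16 (one part)
Product: 17 (2R,3R,4S)-3,7,8-tris(benzyloxy)-2-[4-(benzyloxy)phenyl]-3,4-dihydro-2H-chromen-4-ol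
Conditions: AgBF4, NaHCO3, acetone/H2O (9:1), 0 °C, dark
Reagents that add atoms: water, O
Why: Silver-assisted ionisation of the C4–S bond (SN1) should give the C4 cation, which water captures anti to the 3-benzyloxy group, so the 4β-hydroxyl (3,4-trans, C4 of the lower unit) is set under substrate control.

**Step 12**
Reactants: 16 (1 equiv); 17 (3 equiv)
Product: 18 3,7,8,4′-tetra-O-benzylepioritin-(4β→6)-3,7,8,4′-tetra-O-benzylepioritin-4β-ol (lower 4-OH free)
Conditions: AgBF4 (1.5 equiv), 2,6-di-tert-butyl-4-methylpyridine, THF, 0 °C, dark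
Reagents that add atoms: none
Why: Silver-promoted ionisation of thioether 16 should give the C4 cation, which alkylates C6 of 17 (ortho to O7, para to O1) in a biomimetic Friedel–Crafts interflavan coupling; attack anti to the 3-benzyloxy group sets the upper C4 as 4β, the hindered base removes the acid that would ionise the 4-hydroxyl of 17, and excess 17 is recovered.

**Step 13**
Reactants: 18
Product: 19 epioritin-(4β→6)-epioritin-4β-ol, (2R,3R,4S)-2-(4-hydroxyphenyl)-6-[(2R,3R,4S)-3,7,8-trihydroxy-2-(4-hydroxyphenyl)-3,4-dihydro-2H-chromen-4-yl]-3,4-dihydro-2H-chromene-3,4,7,8-tetrol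
Conditions: H2 (1 atm), Pd/C, EtOAc/MeOH, rt
Reagents that add atoms: none
Why: Hydrogenolysis over palladium should cleave the eight benzyl ethers under neutral conditions, under which the ring C benzylic C–O bonds and the interflavan bond are expected to survive.

**Compound list**

1 | (4S)-4-benzyl-1,3-oxazolidin-2-one | O=C1N[C@@H](Cc2ccccc2)CO1 | starting material
2 | (benzyloxy)acetyl chloride | O=C(Cl)COCc1ccccc1 | starting material
3 | (4S)-4-benzyl-3-[(benzyloxy)acetyl]-1,3-oxazolidin-2-one | O=C(COCc1ccccc1)N1[C@@H](Cc2ccccc2)COC1=O | intermediate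
4 | 4-(benzyloxy)benzaldehyde | O=Cc1ccc(OCc2ccccc2)cc1 | starting material
5 | (4S)-4-benzyl-3-[(2S,3R)-2-(benzyloxy)-3-[4-(benzyloxy)phenyl]-3-hydroxypropanoyl]-1,3-oxazolidin-2-one | O=C([C@@H](OCc1ccccc1)[C@H](O)c1ccc(OCc2ccccc2)cc1)N1[C@@H](Cc2ccccc2)COC1=O | intermediate
6 | (2S,3R)-2-(benzyloxy)-3-[4-(benzyloxy)phenyl]-3-hydroxy-N-methoxy-N-methylpropanamide | CON(C)C(=O)[C@@H](OCc1ccccc1)[C@H](O)c1ccc(OCc2ccccc2)cc1 | intermediate
7 | (2S,3R)-2-(benzyloxy)-3-[4-(benzyloxy)phenyl]-3-hydroxypropanal | O=C[C@@H](OCc1ccccc1)[C@H](O)c1ccc(OCc2ccccc2)cc1 | intermediate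
8 | (1R,2S)-2-(benzyloxy)-1-[4-(benzyloxy)phenyl]-3,3-dimethoxypropan-1-ol | COC(OC)[C@@H](OCc1ccccc1)[C@H](O)c1ccc(OCc2ccccc2)cc1 | intermediate
9 | 3-nitrobenzene-1,2-diol | Oc1cccc([N+](=O)[O-])c1O | starting material
10 | 2-(benzyloxy)-6-nitrophenol | Oc1c(OCc2ccccc2)cccc1[N+](=O)[O-] | intermediate
11 | 2-amino-6-(benzyloxy)phenol | Nc1cccc(OCc2ccccc2)c1O | intermediate
12 | 2-(benzyloxy)-6-diazocyclohexa-2,4-dien-1-one | [N-]=[N+]=C1C=CC=C(OCc2ccccc2)C1=O | intermediate
13 | 2-(benzyloxy)-6-{[(1R,2S)-2-(benzyloxy)-1-[4-(benzyloxy)phenyl]-3,3-dimethoxypropyl]oxy}phenol | COC(OC)[C@@H](OCc1ccccc1)[C@H](Oc1cccc(OCc2ccccc2)c1O)c1ccc(OCc2ccccc2)cc1 | intermediate (not isolated)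
14 | (2R,3R,4S)-3,7-bis(benzyloxy)-2-[4-(benzyloxy)phenyl]-4-methoxy-3,4-dihydro-2H-chromen-8-ol (4β epimer drawn) | c1ccc(COc2ccc([C@H]3Oc4c(ccc(OCc5ccccc5)c4O)[C@H](OC)[C@H]3OCc3ccccc3)cc2)cc1 | intermediate (not isolated)
15 | (2R,3S,4S)-3,7-bis(benzyloxy)-2-[4-(benzyloxy)phenyl]-4-(benzylsulfanyl)-3,4-dihydro-2H-chromen-8-ol | c1ccc(COc2ccc([C@H]3Oc4c(ccc(OCc5ccccc5)c4O)[C@H](SCc4ccccc4)[C@H]3OCc3ccccc3)cc2)cc1 | intermediate
16 | (2R,3S,4S)-3,7,8-tris(benzyloxy)-2-[4-(benzyloxy)phenyl]-4-(benzylsulfanyl)-3,4-dihydro-2H-chromene | c1ccc(COc2ccc([C@H]3Oc4c(ccc(OCc5ccccc5)c4OCc4ccccc4)[C@H](SCc4ccccc4)[C@H]3OCc3ccccc3)cc2)cc1 | intermediate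
17 | (2R,3R,4S)-3,7,8-tris(benzyloxy)-2-[4-(benzyloxy)phenyl]-3,4-dihydro-2H-chromen-4-ol | c1ccc(COc2ccc([C@H]3Oc4c(ccc(OCc5ccccc5)c4OCc4ccccc4)[C@H](O)[C@H]3OCc3ccccc3)cc2)cc1 | intermediate
18 | 3,7,8,4′-tetra-O-benzylepioritin-(4β→6)-3,7,8,4′-tetra-O-benzylepioritin-4β-ol | c1ccc(COc2ccc([C@H]3Oc4c(ccc(OCc5ccccc5)c4OCc4ccccc4)[C@H](c4cc5c(c(OCc6ccccc6)c4OCc4ccccc4)O[C@H](c4ccc(OCc6ccccc6)cc4)[C@H](OCc4ccccc4)[C@H]5O)[C@H]3OCc3ccccc3)cc2)cc1 | intermediate
19 | epioritin-(4β→6)-epioritin-4β-ol | Oc1ccc([C@H]2Oc3c(ccc(O)c3O)[C@H](c3cc4c(c(O)c3O)O[C@H](c3ccc(O)cc3)[C@H](O)[C@H]4O)[C@H]2O)cc1 | target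

**Total step count:** 13. **Longest linear sequence:** 10 steps (steps 1–5 and 9–13).

**Steps most likely to fail**

Step 9. The carbenoid may be lost to Wolff-type ring contraction, to a second insertion into the phenol it has just unveiled or to attack on the electron-rich arenes, and the Lewis acid may ionise the acyclic C2–O1 benzylic ether before ring closure. The fallback forms O1–C8a by nucleophilic aromatic substitution and still closes ring C in the same flask. Commercial 2-fluoro-6-hydroxybenzaldehyde is benzylated (BnBr, K2CO3) to 2-(benzyloxy)-6-fluorobenzaldehyde F1. Setting out from 8, its potassium alkoxide (KN(SiMe3)2, THF, 0 °C → rt) displaces the fluoride ortho to the formyl group to give 2-(benzyloxy)-6-{[(1R,2S)-2-(benzyloxy)-1-[4-(benzyloxy)phenyl]-3,3-dimethoxypropyl]oxy}benzaldehyde F2. Without isolation the mixture is diluted with CH2Cl2 and treated with excess Me3SiOTf at −20 °C to close ring C at C4a, giving the 8-formyl-4-methoxyflavan F3. Baeyer–Villiger oxidation (mCPBA, NaHCO3) gives the 8-formate of 14 F4, methanolysis (K2CO3, MeOH) gives 14, now isolated, and thiolysis (BnSH, Me3SiOTf, −40 °C) returns the route to 15.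

Step 12. The cation may alkylate the free 4-hydroxyl of 17 (ether-linked dimer) or C5 instead of C6, and 17 may itself ionise and start chain growth. The fallback exchanges the roles of the two monomers. Setting out from 16 and 17, alcohol 17 is ionised with catalytic Me3SiOTf at −78 °C in CH2Cl2 in the presence of excess thioether 16, whose sulfanyl group is not activated by the hard Lewis acid and caps the lower unit. This gives 3,7,8,4′-tetra-O-benzylepioritin-(4β→6)-3,7,8,4′-tetra-O-benzyl-4β-(benzylsulfanyl)epioritin F5. Hydrolysis with AgBF4 and NaHCO3 in wet acetone then returns the route to 18.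

Step 13. Hydrogenolysis may also remove the doubly activated benzylic 4-hydroxyl of the lower unit. The fallback masks that hydroxyl first. Setting out from 17, silylation (t-BuMe2SiOTf, 2,6-lutidine) gives the 4-O-tert-butyldimethylsilyl ether of 17 F6. Coupling with 16 (AgBF4, hindered pyridine, THF) gives the 4-O-silyl ether of 18 F7, hydrogenolysis (H2, Pd/C, EtOAc) gives the free phenolic 4-O-silyl ether of 19 F8, and desilylation (Bu4NF buffered with AcOH, THF, 0 °C, under argon) arrives at 19.

**Further compounds**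

F1 | step 9 | 2-(benzyloxy)-6-fluorobenzaldehyde | O=Cc1c(F)cccc1OCc1ccccc1
F2 | step 9 | 2-(benzyloxy)-6-{[(1R,2S)-2-(benzyloxy)-1-[4-(benzyloxy)phenyl]-3,3-dimethoxypropyl]oxy}benzaldehyde | COC(OC)[C@@H](OCc1ccccc1)[C@H](Oc1cccc(OCc2ccccc2)c1C=O)c1ccc(OCc2ccccc2)cc1
F3 | step 9 | (2R,3R,4S)-3,7-bis(benzyloxy)-2-[4-(benzyloxy)phenyl]-4-methoxy-3,4-dihydro-2H-chromene-8-carbaldehyde | c1ccc(COc2ccc([C@H]3Oc4c(ccc(OCc5ccccc5)c4C=O)[C@H](OC)[C@H]3OCc3ccccc3)cc2)cc1
F4 | step 9 | (2R,3R,4S)-3,7-bis(benzyloxy)-2-[4-(benzyloxy)phenyl]-4-methoxy-3,4-dihydro-2H-chromen-8-yl formate | c1ccc(COc2ccc([C@H]3Oc4c(ccc(OCc5ccccc5)c4OC=O)[C@H](OC)[C@H]3OCc3ccccc3)cc2)cc1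
F5 | step 12 | 3,7,8,4′-tetra-O-benzylepioritin-(4β→6)-3,7,8,4′-tetra-O-benzyl-4β-(benzylsulfanyl)epioritin | c1ccc(COc2ccc([C@H]3Oc4c(ccc(OCc5ccccc5)c4OCc4ccccc4)[C@H](c4cc5c(c(OCc6ccccc6)c4OCc4ccccc4)O[C@H](c4ccc(OCc6ccccc6)cc4)[C@H](OCc4ccccc4)[C@H]5SCc4ccccc4)[C@H]3OCc3ccccc3)cc2)cc1
F6 | step 13 | 4-O-tert-butyldimethylsilyl ether of 17 | c1ccc(COc2ccc([C@H]3Oc4c(ccc(OCc5ccccc5)c4OCc4ccccc4)[C@H](O[Si](C)(C)C(C)(C)C)[C@H]3OCc3ccccc3)cc2)cc1
F7 | step 13 | 4-O-tert-butyldimethylsilyl ether (lower unit) of 18 | c1ccc(COc2ccc([C@H]3Oc4c(ccc(OCc5ccccc5)c4OCc4ccccc4)[C@H](c4cc5c(c(OCc6ccccc6)c4OCc4ccccc4)O[C@H](c4ccc(OCc6ccccc6)cc4)[C@H](OCc4ccccc4)[C@H]5O[Si](C)(C)C(C)(C)C)[C@H]3OCc3ccccc3)cc2)cc1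
F8 | step 13 | 4-O-tert-butyldimethylsilyl ether (lower unit) of 19 | Oc1ccc([C@H]2Oc3c(ccc(O)c3O)[C@H](c3cc4c(c(O)c3O)O[C@H](c3ccc(O)cc3)[C@H](O)[C@H]4O[Si](C)(C)C(C)(C)C)[C@H]2O)cc1
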